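Follow one substrate molecule.

| flask | substrate | reagent | capture agent | free catalyst | remark | time |
|---|---|---|---|---|---|---|
| zeta | 0.14 M | 1.2 equiv | 0.014 M | 2.5 mol% | run made earlier |  |
| alpha | 0.14 M | 1.2 equiv | 0.014 M | 10 mol% | run made earlier |  |
| flask | 0.14 M | 1.20 equiv | 0.0140 M | 5.1 mol% |  | 2.0 h |

- zeta (time / h: substrate / %, target / %, isomer of the product / %): 0.200: 58.1, 31.7, 9.8; 0.417: 36.6, 38.9, 24.1; 1.00: 12.3, 39.0, 47.6; 2.50: 0, 41.6, 53.2
- alpha (time / h: substrate / %, target / %, isomer of the product / %): 0.333: 0.6, 41.3, 55.0; 0.833: 0, 43.7, 55.7; 1.50: 1.4, 41.7, 55.7; 2.50: 0, 40.0, 58.2

(standard deviation of a reading: 1 percentage point)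

- the reaction counts as stopped when no species that holds the substrate changes by six tenths of a point or more over the second half of the time

1. why nothing more happens at 2.0 h, or that something still does (it is still moving / the reagent has run out first / forward and back rates have come level / no working catalyst is left / all of the substrate has reacted)
2. conversion of substrate at 2.0 h
3. amount of target at 2.0 h, in percent of the substrate charged
4. amount of isomer of the product at 2.0 h, in percent of the substrate charged

- The molecule can end as target or as isomer, or it can drop out of the count. We define the leak φ as the share of the substrate charged that reads as none of substrate, target or isomer: the alpha run gives φ = 1.68% as a mean of its readings, good to about 0.87 percentage points.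
- Now turn the question round: what would make this flask halt with substrate left? If one reagent goes with each substrate, its reagent would have to lie below one equivalent, yet 1.20 equiv is charged.
- Or its catalyst would have to be lost. If each leaked molecule holds one catalyst, the loading would have to fall to φ, but this flask has 5.1 mol%, which is 3.04 times φ.
- Or it would have to be slow. The zeta run read 12.3% substrate at 1.00 h, so, taking first-order decay with rate proportional to loading, we reckon 0.0194% for this flask at 2.0 h.
- So we expect this flask to stop with nearly all the substrate reacted, with target near 41.7% and isomer near 56.2%, the alpha means, and 32.9% of the catalyst held by the leak.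
- The forecast, which differs from us on the ending, gave as its ending that forward and back rates have come level, with conversion 99.9%, target 41.7% and isomer 56%, saying “That points to equilibrium rather than kinetic partitioning”.
- This flask ends thus: all of the substrate has reacted, with conversion >99.9%, target 42.9% and isomer 55.7%. In this flask substrate is the limiting reagent, with 0% of its charge left against 17% of the charge of reagent.

    substrate + free catalyst ⇌ catalyst intermediate A (K = 59.0 L mol⁻¹, k = 1.56 L mol⁻¹ s⁻¹)
    reagent + catalyst intermediate A → catalyst intermediate B (k = 0.281 L mol⁻¹ s⁻¹)
    catalyst intermediate B → free catalyst + target (k = 0.873 s⁻¹)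
    target + free catalyst ⇌ isomer of the product + free catalyst, rate k4*[free catalyst]*[target] forward; the back reaction follows from the equilibrium constant (K = 1.30, k = 1.09 L mol⁻¹ s⁻¹)
    catalyst intermediate B + capture agent → trapped intermediate (k = 0.975 L mol⁻¹ s⁻¹)

- In this flask the trapped intermediate holds 28.0% of the catalyst at 2.00 h, against our 32.9%. A neighbour flask, like this one but charged with 2 mol% of free catalyst, has 1.19 times φ, so the same leak reckons 84.0% of its catalyst trapped. That neighbour flask shows 66.8% of its catalyst as trapped intermediate at 2.00 h, which is 1.34% of its substrate charged, and it still holds 6.70% of that charge as substrate.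

The numbers in the tables stem from a simulated flask with constants of no real substance; scatter was added.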